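**Strategy.** In eudesmane numbering, ring A is disconnected across C1–C10 and C4–C5. C1–C4 with C15 then come from one reagent, methyl 3-oxopent-4-enoate, and ring B is the chiral-pool ketone (+)-dihydrocarvone, whose stereocentre is C7. A Robinson-type annulation of its (R)-1-phenylethylamine imine closes ring A in one operation (Michael addition at C10, then condensation of C4 on C5). It delivers all fifteen skeletal carbons with C15 already a carboxyl. The C3 carbonyl left behind serves as a relay: reduction to the 3β-alcohol and a reductive allylic transposition set the 5α-hydrogen and the C3=C4 alkene. Side-chain oxidation and late attachment of the (Z)-coumarate finish the target.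

Key step: step 4

Remark: eudesmane numbering is used (ring A: C1–C5 and C10; ring B: C5–C10; C14 on C10, C15 on C4, C11–C13 on C7); commercial (+)-dihydrocarvone contains some C2 epimer, which is immaterial because that centre is planarised in step 4.

Step 1
Reactants: 1 acrolein; 2 methyl acetate
Product: 3 methyl 3-hydroxypent-4-enoate (racemic)
Conditions: LiN(i-Pr)2, THF, −78 °C, 2 then 1; AcOH quench
Reagents that add atoms: none
Why: Directed aldol addition of the lithium ester enolate to the aldehyde carbon of acrolein (1,2-addition at low temperature); the carbinol centre is racemic and is erased in step 2.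

Step 2
Reactants: 3 methyl 3-hydroxypent-4-enoate
Product: 4 methyl 3-oxopent-4-enoate (Nazarov reagent)
Conditions: Dess–Martin periodinane, CH2Cl2, 0 °C → rt; hydroquinone (trace); used at once
Reagents that add atoms: none
Why: Dess–Martin oxidation of the allylic β-hydroxy ester should give the vinyl β-keto ester under non-basic conditions that limit its polymerisation.

Step 3
Reactants: 5 (+)-dihydrocarvone; 6 (R)-1-phenylethylamine
Product: 7 (5R)-2-methyl-N-[(1R)-1-phenylethyl]-5-(prop-1-en-2-yl)cyclohexan-1-imine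
Conditions: TsOH·H2O (cat.), toluene, reflux, Dean–Stark
Reagents that add atoms: none
Why: Acid-catalysed ketimine condensation with azeotropic removal of water; the bought stereocentre (future C7) is not touched.

Step 4
Reactants: 7 the imine; 4 methyl 3-oxopent-4-enoate
Product: 9 methyl (7R,10S)-3-oxoeudesma-4,11-dien-15-oate, via Michael adduct imine 8 (not isolated)
Conditions: hydroquinone (cat.), THF, 0 °C → rt; then AcOH, 50 °C, same flask
Reagents that add atoms: none
Why: The imine reacts through its more substituted secondary enamine tautomer, which adds to the vinyl terminus of 4 in an aza-ene-like Michael addition with internal N–H to carbon proton transfer and forms C1–C10 at the methyl-bearing carbon; acetic acid then converts the ketimine of 8 into an iminium ion that is attacked by the enol of the β-keto ester at C4 and loses the auxiliary amine by β-elimination, forming C4–C5 as the C4=C5 alkene. The closest known reaction is the Robinson annulation of 1-phenylethylamine imines of 2-methylcyclohexanones with alkyl vinyl ketones, run here with the Nazarov reagent, which is itself known to annulate enamines. Ring A closes in a 6-(enolendo)-exo-trig Mannich/Knoevenagel mode. The new quaternary centre C10 is controlled by the (R)-1-phenylethyl group, chosen to deliver the acceptor to the enamine face that leaves the C10 methyl cis to the C7 isopropenyl group; C7 is bought and unchanged. The step needs regioselectivity for C10 over C6 (secured by the more substituted enamine and the cyclic transition state), facial selectivity against the ring's own preference for the C10 epimer (secured by the auxiliary) and chemoselectivity against polymerisation of 4 (low temperature, inhibitor, slight excess).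

Step 5
Reactants: 9 methyl (7R,10S)-3-oxoeudesma-4,11-dien-15-oate
Product: 10 methyl (3S,7R,10S)-3-hydroxyeudesma-4,11-dien-15-oate (3β-alcohol)
Conditions: NaBH4, CeCl3·7H2O, MeOH, −78 → −20 °C
Reagents that add atoms: none
Why: Luche 1,2-reduction of the enone; axial hydride delivery on the α face, opposite the angular 10β-methyl, should give the pseudo-equatorial 3β-alcohol, as with 4-en-3-one steroids, while the ester and isopropenyl group are inert (any 3α epimer is removed, since it would relay to the cis ring fusion).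

Step 6
Reactants: 10 methyl (3S,7R,10S)-3-hydroxyeudesma-4,11-dien-15-oate
Product: 13 methyl (5R,7R,10R)-eudesma-3,11-dien-15-oate, via N-allyl sulfonylhydrazone 11 (not isolated), via allylic diazene 12 (not isolated)
Conditions: PPh3, DEAD, IPNBSH (N-isopropylidene-N'-2-nitrobenzenesulfonylhydrazine), THF, 0 °C → rt; then CF3CH2OH/H2O (1:1), rt
Reagents that add atoms: none
Why: Mitsunobu displacement with inversion places nitrogen on the α face of C3; hydrazone hydrolysis and loss of sulfinic acid give the monoalkyl diazene, whose retro-ene loss of N2 (reductive allylic transposition) delivers hydrogen suprafacially to the α face of C5 and moves the alkene to C3=C4, so the 3β-alcohol sets the 5α-H trans ring fusion.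

Step 7
Reactants: 13 methyl (5R,7R,10R)-eudesma-3,11-dien-15-oate
Product: 15 methyl (5R,7R,10R)-12-oxoeudesma-3,11(13)-dien-15-oate, via allylic alcohol 14 (not isolated)
Conditions: SeO2 (0.5 equiv), t-BuOOH, CH2Cl2, rt; then MnO2, CH2Cl2, rt
Reagents that add atoms: selenium dioxide (O=[Se]=O), reoxidised by tert-butyl hydroperoxide (CC(C)(C)OO), the terminal oxygen source
Why: SeO2 allylic oxidation (ene reaction, then [2,3]-sigmatropic shift) should attack only the electron-rich isopropenyl group at its methyl carbon, because the ring A alkene is a deactivated enoate; MnO2 converges the alcohol/aldehyde mixture on the enal.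

Step 8
Reactants: 15 methyl (5R,7R,10R)-12-oxoeudesma-3,11(13)-dien-15-oate
Product: 16 (5R,7R,10R)-15-methoxy-15-oxoeudesma-3,11(13)-dien-12-oic acid
Conditions: NaClO2, NaH2PO4, 2-methyl-2-butene, t-BuOH/H2O, 0 °C → rt
Reagents that add atoms: sodium chlorite ([Na+].[O-]Cl=O)
Why: Pinnick oxidation converts the α-methylene aldehyde to the acrylic acid without touching either alkene, the hypochlorite being trapped by the scavenger alkene.

Step 9
Reactants: 16 (5R,7R,10R)-15-methoxy-15-oxoeudesma-3,11(13)-dien-12-oic acid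
Product: 17 (5R,7R,10R)-15-hydroxyeudesma-3,11(13)-dien-12-oic acid
Conditions: i-Bu2AlH (5 equiv), CH2Cl2, −78 °C; aq. potassium sodium tartrate, then pH 3
Reagents that add atoms: none
Why: Hydride reduction of the conjugated methyl ester to the allylic alcohol (1,2-selective); the first equivalent converts the acrylic acid into its aluminium carboxylate, which should resist hydride at −78 °C.

Step 10
Reactants: 17 (5R,7R,10R)-15-hydroxyeudesma-3,11(13)-dien-12-oic acid
Product: 18 2-(trimethylsilyl)ethoxymethyl (5R,7R,10R)-15-hydroxyeudesma-3,11(13)-dien-12-oate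
Conditions: SEMCl (1.05 equiv), i-Pr2NEt, CH2Cl2, −20 → 0 °C
Reagents that add atoms: 2-(trimethylsilyl)ethoxymethyl chloride (C[Si](C)(C)CCOCCl)
Why: O-alkylation of the carboxylate by the chloromethyl ether (SEM ester formation) is much faster than etherification of the primary alcohol at low temperature with a hindered amine base.

Step 11
Reactants: 19 tert-butyl(4-ethynylphenoxy)dimethylsilane
Product: 20 3-[4-(tert-butyldimethylsilyloxy)phenyl]prop-2-ynoic acid
Conditions: n-BuLi, THF, −78 °C; CO2; cold 1 M HCl
Reagents that add atoms: carbon dioxide (O=C=O)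
Why: Deprotonation of the terminal alkyne and carboxylation of the lithium acetylide; the aryl silyl ether tolerates both at low temperature.

Step 12
Reactants: 20 3-[4-(tert-butyldimethylsilyloxy)phenyl]prop-2-ynoic acid
Product: 21 (2Z)-3-[4-(tert-butyldimethylsilyloxy)phenyl]prop-2-enoic acid
Conditions: H2 (1 atm), Pd/CaCO3 poisoned with Pb(OAc)2 (Lindlar catalyst), quinoline, EtOAc, rt, stopped at one equivalent
Reagents that add atoms: none
Why: Lindlar semihydrogenation adds hydrogen syn on the poisoned palladium surface and should give the (Z)-alkene.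

Step 13
Reactants: 18 the SEM ester alcohol; 21 the (Z)-acid
Product: 22 2-(trimethylsilyl)ethoxymethyl (5R,7R,10R)-15-{[(2Z)-3-(4-tert-butyldimethylsilyloxyphenyl)prop-2-enoyl]oxy}eudesma-3,11(13)-dien-12-oate
Conditions: EDC·HCl, DMAP (cat.), CH2Cl2, 0 °C, dark
Reagents that add atoms: none
Why: Steglich-type carbodiimide esterification of the primary allylic alcohol by acyl transfer, which leaves the allylic C–O bond and the (Z)-alkene untouched at low temperature in the dark.

Step 14
Reactants: 22 the doubly protected ester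
Product: 23 (5R,7R,10R)-15-{[(2Z)-3-(4-hydroxyphenyl)prop-2-enoyl]oxy}eudesma-3,11(13)-dien-12-oic acid (target)
Conditions: n-Bu4NF, AcOH (1:1), THF, 0 °C → rt, dark
Reagents that add atoms: none
Why: Fluoride-induced desilylation cleaves the aryl silyl ether and fragments the SEM ester (loss of fluorosilane, ethylene and formaldehyde); the acetic acid buffer should keep the phenol protonated and so protect the (Z)-alkene and the allylic ester.

**Compound list**

1 | acrolein | C=CC=O | starting material
2 | methyl acetate | CC(=O)OC | starting material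
3 | methyl 3-hydroxypent-4-enoate (racemic) | C=CC(O)CC(=O)OC | intermediate
4 | methyl 3-oxopent-4-enoate (Nazarov reagent) | C=CC(=O)CC(=O)OC | intermediate
5 | (+)-dihydrocarvone, (2R,5R)-2-methyl-5-(prop-1-en-2-yl)cyclohexan-1-one | CC(=C)[C@@H]1CC[C@@H](C)C(=O)C1 | starting material
6 | (R)-(+)-1-phenylethylamine | C[C@@H](N)c1ccccc1 | starting material
7 | (5R)-2-methyl-N-[(1R)-1-phenylethyl]-5-(prop-1-en-2-yl)cyclohexan-1-imine (major C2 epimer drawn) | CC(=C)[C@@H]1CC[C@@H](C)C(=N[C@H](C)c2ccccc2)C1 | intermediate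
8 | methyl 5-[(1S,4R)-1-methyl-2-{[(1R)-1-phenylethyl]imino}-4-(prop-1-en-2-yl)cyclohexyl]-3-oxopentanoate | CC(=C)[C@@H]1CC[C@@](C)(CCC(=O)CC(=O)OC)C(=N[C@H](C)c2ccccc2)C1 | intermediate
9 | methyl (7R,10S)-3-oxoeudesma-4,11-dien-15-oate, i.e. methyl (4aS,7R)-4a-methyl-2-oxo-7-(prop-1-en-2-yl)-2,3,4,4a,5,6,7,8-octahydronaphthalene-1-carboxylate | CC(=C)[C@@H]1CC[C@@]2(C)CCC(=O)C(C(=O)OC)=C2C1 | intermediate
10 | methyl (3S,7R,10S)-3-hydroxyeudesma-4,11-dien-15-oate (3β-OH) | CC(=C)[C@@H]1CC[C@@]2(C)CC[C@H](O)C(C(=O)OC)=C2C1 | intermediate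
11 | methyl 3α-[N-(2-nitrophenylsulfonyl)-N'-isopropylidenehydrazino]eudesma-4,11-dien-15-oate | CC(=C)[C@@H]1CC[C@@]2(C)CC[C@@H](N(N=C(C)C)S(=O)(=O)c3ccccc3[N+](=O)[O-])C(C(=O)OC)=C2C1 | intermediate
12 | methyl 3α-diazenyleudesma-4,11-dien-15-oate | CC(=C)[C@@H]1CC[C@@]2(C)CC[C@@H](N=N)C(C(=O)OC)=C2C1 | intermediate
13 | methyl (5R,7R,10R)-eudesma-3,11-dien-15-oate (5α-H, trans-fused) | CC(=C)[C@@H]1CC[C@@]2(C)CCC=C(C(=O)OC)[C@@H]2C1 | intermediate
14 | methyl (5R,7R,10R)-12-hydroxyeudesma-3,11(13)-dien-15-oate | OCC(=C)[C@@H]1CC[C@@]2(C)CCC=C(C(=O)OC)[C@@H]2C1 | intermediate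
15 | methyl (5R,7R,10R)-12-oxoeudesma-3,11(13)-dien-15-oate | O=CC(=C)[C@@H]1CC[C@@]2(C)CCC=C(C(=O)OC)[C@@H]2C1 | intermediate
16 | (5R,7R,10R)-15-methoxy-15-oxoeudesma-3,11(13)-dien-12-oic acid | OC(=O)C(=C)[C@@H]1CC[C@@]2(C)CCC=C(C(=O)OC)[C@@H]2C1 | intermediate
17 | (5R,7R,10R)-15-hydroxyeudesma-3,11(13)-dien-12-oic acid | OC(=O)C(=C)[C@@H]1CC[C@@]2(C)CCC=C(CO)[C@@H]2C1 | intermediate
18 | 2-(trimethylsilyl)ethoxymethyl (5R,7R,10R)-15-hydroxyeudesma-3,11(13)-dien-12-oate | C=C(C(=O)OCOCC[Si](C)(C)C)[C@@H]1CC[C@@]2(C)CCC=C(CO)[C@@H]2C1 | intermediate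
19 | tert-butyl(4-ethynylphenoxy)dimethylsilane | C#Cc1ccc(O[Si](C)(C)C(C)(C)C)cc1 | starting material
20 | 3-[4-(tert-butyldimethylsilyloxy)phenyl]prop-2-ynoic acid | OC(=O)C#Cc1ccc(O[Si](C)(C)C(C)(C)C)cc1 | intermediate
21 | (2Z)-3-[4-(tert-butyldimethylsilyloxy)phenyl]prop-2-enoic acid | OC(=O)/C=C\c1ccc(O[Si](C)(C)C(C)(C)C)cc1 | intermediate
22 | 2-(trimethylsilyl)ethoxymethyl (5R,7R,10R)-15-{[(2Z)-3-(4-tert-butyldimethylsilyloxyphenyl)prop-2-enoyl]oxy}eudesma-3,11(13)-dien-12-oate | C=C(C(=O)OCOCC[Si](C)(C)C)[C@@H]1CC[C@@]2(C)CCC=C(COC(=O)/C=C\c3ccc(O[Si](C)(C)C(C)(C)C)cc3)[C@@H]2C1 | intermediate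
23 | 2-[(2R,4aR,8aR)-8-({[(2Z)-3-(4-hydroxyphenyl)prop-2-enoyl]oxy}methyl)-4a-methyl-1,2,3,4,4a,5,6,8a-octahydronaphthalen-2-yl]prop-2-enoic acid | C=C(C(=O)O)[C@@H]1CC[C@@]2(C)CCC=C(COC(=O)/C=C\c3ccc(O)cc3)[C@@H]2C1 | target

**Step count.** Total: 14 steps. Longest linear sequence: 11 steps (steps 1, 2, 4–10, 13, 14).

**Steps most likely to fail**

Step 4. The vinyl ketone 4 may polymerise before it is intercepted, the enamine nitrogen may cyclise onto the C3 ketone instead of C4 closing on C5, or the auxiliary may not fully override the ring's own facial preference at C10. The fallback sets out from imine 7 and introduces C15 after the annulation. Michael addition to methyl vinyl ketone (THF, rt), hydrolysis with aqueous AcOH and aldol condensation with NaOMe in MeOH should give (4aS,7R)-4a-methyl-7-(prop-1-en-2-yl)-4,4a,5,6,7,8-hexahydronaphthalen-2(3H)-one F1. Iodination at C4 (I2, pyridine, CH2Cl2) should give the 4-iodo enone F2. Methoxycarbonylation (Pd(OAc)2, PPh3, CO, MeOH, Et3N, DMF) comes back to the route at 9.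

Step 6. The activated C3 alcohol may eliminate to the conjugated dienoate, or displacement at the hindered allylic carbon may be slow or ionise, which would break the stereochemical relay from C3 to C5. The fallback sets out from 9 and fixes C5 by thermodynamic protonation instead. Dissolving-metal reduction (Li, liquid NH3, t-BuOH, THF, −78 °C) should give the trans-fused methyl 3-oxo-5α-eudesm-11-en-15-oate F3. NaH and PhNTf2 in THF should give the enol triflate methyl 3-(trifluoromethylsulfonyloxy)-5α-eudesma-3,11-dien-15-oate F4. Reduction with Pd(OAc)2, PPh3, HCO2H and n-Bu3N in DMF comes back to the route at 13.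

Step 9. Chemoselectivity between the two carboxyl groups may be lost, through hydride attack on the aluminium carboxylate or a stalled ester reduction. The fallback sets out from 13 and changes the order so that no free acid meets the hydride. Reduction with i-Bu2AlH should give (5R,7R,10R)-eudesma-3,11-dien-15-ol F5. Esterification with 21 (EDC·HCl, DMAP, 0 °C) should give the (Z)-4-silyloxycinnamate F6, whose allylic ester deactivates the ring A alkene. SeO2/t-BuOOH, then MnO2, should then oxidise the isopropenyl group to the enal F7. NaClO2 oxidation should give the silyl-protected acid F8, and n-Bu4NF/AcOH comes back to the route at 23.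

Further compounds
F1 | step 4 | (4aS,7R)-4a-methyl-7-(prop-1-en-2-yl)-4,4a,5,6,7,8-hexahydronaphthalen-2(3H)-one | CC(=C)[C@@H]1CC[C@@]2(C)CCC(=O)C=C2C1
F2 | step 4 | (4aS,7R)-1-iodo-4a-methyl-7-(prop-1-en-2-yl)-4,4a,5,6,7,8-hexahydronaphthalen-2(3H)-one | CC(=C)[C@@H]1CC[C@@]2(C)CCC(=O)C(I)=C2C1
F3 | step 6 | methyl 3-oxo-5α-eudesm-11-en-15-oate (trans-fused, 4α-ester, enolisable at C4) | CC(=C)[C@@H]1CC[C@@]2(C)CCC(=O)[C@@H](C(=O)OC)[C@@H]2C1
F4 | step 6 | methyl 3-(trifluoromethylsulfonyloxy)-5α-eudesma-3,11-dien-15-oate | CC(=C)[C@@H]1CC[C@@]2(C)CCC(OS(=O)(=O)C(F)(F)F)=C(C(=O)OC)[C@@H]2C1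
F5 | step 9 | (5R,7R,10R)-eudesma-3,11-dien-15-ol | CC(=C)[C@@H]1CC[C@@]2(C)CCC=C(CO)[C@@H]2C1
F6 | step 9 | (5R,7R,10R)-eudesma-3,11-dien-15-yl (2Z)-3-[4-(tert-butyldimethylsilyloxy)phenyl]prop-2-enoate | CC(=C)[C@@H]1CC[C@@]2(C)CCC=C(COC(=O)/C=C\c3ccc(O[Si](C)(C)C(C)(C)C)cc3)[C@@H]2C1
F7 | step 9 | (5R,7R,10R)-12-oxoeudesma-3,11(13)-dien-15-yl (2Z)-3-[4-(tert-butyldimethylsilyloxy)phenyl]prop-2-enoate | O=CC(=C)[C@@H]1CC[C@@]2(C)CCC=C(COC(=O)/C=C\c3ccc(O[Si](C)(C)C(C)(C)C)cc3)[C@@H]2C1
F8 | step 9 | (5R,7R,10R)-15-{[(2Z)-3-(4-tert-butyldimethylsilyloxyphenyl)prop-2-enoyl]oxy}eudesma-3,11(13)-dien-12-oic acid | OC(=O)C(=C)[C@@H]1CC[C@@]2(C)CCC=C(COC(=O)/C=C\c3ccc(O[Si](C)(C)C(C)(C)C)cc3)[C@@H]2C1
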